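**The choice.** The decay of the intermediate climbs with temperature faster than its coupling to partner, 106 kJ mol⁻¹ against 76.0 kJ mol⁻¹, so heat should waste more of it. I had to choose which flask to repeat, and whether to leave its partner charge alone.

in all of them: substrate 0.20 M; partner 0.600 equiv; time 3.0 min
- Wednesday's: at 70 °C until 2.0 min, from then on at 110 °C
- Friday's: temperature 70 °C
- Tuesday's: temperature 90 °C
- Sunday's: temperature 110 °C

    substrate → intermediate (k1 = 0.00220 s⁻¹, Ea1 = 112 kJ mol⁻¹)
    partner + intermediate → target (k2 = 0.0380 M⁻¹ s⁻¹, Ea2 = 76.0 kJ mol⁻¹)
    intermediate → decomposed reagent (k3 = 0.00343 s⁻¹, Ea3 = 106 kJ mol⁻¹)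
    target ⇌ isomer of the product (K4 = 0.125, k4 = 0.0133 s⁻¹, Ea4 = 88.0 kJ mol⁻¹, ΔH4 = −19.0 kJ mol⁻¹)
    (constants at 70 °C)

- all constants are for 70 °C and move with temperature by the activation energies and enthalpies

- which flask leads in amount of target, in percent of the substrate charged ("all alike" within 1.5 percentage points) (Wednesday's / Friday's / Tuesday's / Sunday's / all alike)
- how much target is there at the end, in percent of the substrate charged: Wednesday's
- how much target is there at the end, in percent of the substrate charged: Friday's
- how much target is there at the end, in percent of the substrate charged: Tuesday's
- how much target is there at the end, in percent of the substrate charged: Sunday's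

**One molecule.** I followed one molecule of intermediate to its fork, where it either couples or decays. Let b be the partner left, as a fraction of the substrate charge. The chance of coupling is then b/(b+E), with E the decay constant over the coupling constant times the substrate concentration. At 70 °C, E is 0.451. This even point, a selectivity factor, is the partner level at which both exits are equally likely. Sunday's, at 110 °C, has 1.35. For Tuesday's, at 90 °C, I took the geometric mean, 0.781.

**The reckoning.** With the full 0.600 equiv of partner, the first molecules couple at 57.1 % on Friday's, 43.4 % on Tuesday's and 30.7 % on Sunday's. Coupling uses partner, so for Tuesday's and Sunday's I recomputed the chance at the mean partner level. That gave 32.9 % for Tuesday's and 24.8 % for Sunday's.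

Tuesday's converts about 95.4 % of its substrate, so about 31.4 % of the charge couples. Coupled product equilibrates quickly, since on Tuesday's its relaxation half-life of 0.760 s is far shorter than the run. Removing the isomer leaves 28.8 % target on Tuesday's and 23.4 % on Sunday's.

Friday's converts about 32.7 %, so even at its first chance it stays below 18.7 % coupled, less than Tuesday's. On Wednesday's, about 76.8 % of the substrate remains at the change and then meets Sunday's even point, so I placed that flask near Sunday's without a figure. I decided to repeat Tuesday's and leave the partner charge as it was.

**The forecast.** The forecast also chose Tuesday's, giving 25.4 % for Wednesday's, 8.2 % for Friday's, 29.7 % for Tuesday's and 23.9 % for Sunday's. Its grounds included this: “The target-isomer equilibrium is fast at all these temperatures”. Its Tuesday's figure stood above mine, and so did its Sunday's figure.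

**The result.** The simulation put Tuesday's first, with 25.3 % on Wednesday's, 7.74 % on Friday's, 29.5 % on Tuesday's and 23.9 % on Sunday's.

**Still moving?** Sunday's stayed at 23.9 % when left ten times as long. Tuesday's still held 3.21 % substrate and 3.33 % intermediate at 3.00 min. Its 47 % of partner gives b = 0.280 and a chance of 26.4 %, so about 1.7 percentage points more should couple; its target rose from 29.5 % at 3.00 min to 31.0 % at 30.0 min. Friday's had 80.9 % of the charge still to cross by 30.0 min. The mean of its chances at the two partner readings is 40.8 %, so about 33.0 % of the charge should couple, and its target rose from 7.74 % at 3.00 min to 37.4 % at 30.0 min.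

The numbers are assumed; the rest is arithmetic.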